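**Plan**

- Numbering: the side chain runs from C1' (benzylic) to C17' (methyl), with the carbinol at C16'. Retrosynthetically the three O–Si bonds go first, then C7'–C8' and C9'–C10' are cut together. This exposes the cis C8'=C9' unit, an unsubstituted CH=CH between saturated C7' and the doubly allylic C10', as acetylene flanked by a 7-arylheptyl nucleophile and a (Z)-allylic bromide. The resorcinol ring is the only ring and is bought; no ring is formed.
- The arylheptyl piece is cut at C1'–C2' (benzylic bromide plus 6-chlorohexyl Grignard). The allylic bromide is cut at C10'–C11' (formaldehyde) and at C12'–C13' (a second acetylene carbocupration of a C13'–C17' iodide).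
- Forward: ester to benzylic bromide, copper-catalysed chain extension, iodide (steps 1–5); (S)-pent-4-en-2-ol to iodide, Z-vinyl iodide, Z-allylic alcohol, bromide (steps 6–11); three-component union (step 12); desilylation (step 13).
- Stereochemistry: C16' (S) is carried from (S)-pent-4-en-2-ol and is never a reacting centre. Both Z alkenes arise from syn-addition of a cuprate across acetylene and are retained in every later step.

Key step: step 12

Assumption: C16' is S, as read from the target SMILES; all three hydroxyls are masked as tert-butyldimethylsilyl (TBS) ethers so that one fluoride treatment frees them (TBSO = tert-butyldimethylsilyloxy).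

**Route**

Step 1
Reactants: 1 methyl 3,5-dihydroxybenzoate
Product: 2 methyl 3,5-bis(tert-butyldimethylsilyloxy)benzoate
Conditions: TBSCl (2.4 equiv), imidazole (5 equiv), DMF, rt
Reagents that add atoms: tert-butyldimethylsilyl chloride (TBSCl), C[Si](C)(Cl)C(C)(C)C
Why: Imidazole-promoted silylation of phenols (Corey protocol) should cap both hydroxyls while the methyl ester stays intact.

Step 2
Reactants: 2 methyl 3,5-bis(tert-butyldimethylsilyloxy)benzoate
Product: 3 [3,5-bis(tert-butyldimethylsilyloxy)phenyl]methanol
Conditions: DIBAL-H (2.5 equiv), CH2Cl2, −78 → 0 °C; aq. Rochelle salt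
Reagents that add atoms: none
Why: DIBAL-H reduction of an aryl ester to the benzylic alcohol is routine at low temperature and aryl silyl ethers are not attacked by the aluminium hydride.

Step 3
Reactants: 3 [3,5-bis(tert-butyldimethylsilyloxy)phenyl]methanol
Product: 4 3,5-bis(tert-butyldimethylsilyloxy)benzyl bromide
Conditions: CBr4 (1.3 equiv), PPh3 (1.3 equiv), CH2Cl2, 0 °C
Reagents that add atoms: carbon tetrabromide, BrC(Br)(Br)Br
Why: The Appel reaction replaces the benzylic hydroxyl by bromide through SN2 displacement of the alkoxyphosphonium ion under neutral conditions that leave aryl silyl ethers untouched.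

Step 4
Reactants: 4 3,5-bis(tert-butyldimethylsilyloxy)benzyl bromide; 5 1-bromo-6-chlorohexane
Product: 7 1-(7-chloroheptyl)-3,5-bis(tert-butyldimethylsilyloxy)benzene, via 6-chlorohexylmagnesium bromide 6 (not isolated)
Conditions: 5 (1.5 equiv), Mg, THF, 30 °C; then 4, Li2CuCl4 (5 mol %), THF, −78 → 0 °C
Reagents that add atoms: none
Why: Magnesium inserts selectively into the C–Br bond of the bromochloride, and the Grignard reagent should displace the benzylic bromide under copper catalysis (Kochi-type Li2CuCl4 coupling), forming C1'–C2' while the primary chloride is carried through.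

Step 5
Reactants: 7 1-(7-chloroheptyl)-3,5-bis(tert-butyldimethylsilyloxy)benzene
Product: 8 1-(7-iodoheptyl)-3,5-bis(tert-butyldimethylsilyloxy)benzene
Conditions: NaI (5 equiv), butanone, reflux
Reagents that add atoms: sodium iodide, [Na+].[I-]
Why: Finkelstein exchange (SN2, driven by precipitation of NaCl) turns the primary chloride into the iodide needed for clean iodine–lithium exchange.

Step 6
Reactants: 9 (S)-pent-4-en-2-ol
Product: 10 (S)-2-(tert-butyldimethylsilyloxy)pent-4-ene
Conditions: TBSCl (1.2 equiv), imidazole (2.5 equiv), CH2Cl2, rt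
Reagents that add atoms: tert-butyldimethylsilyl chloride (TBSCl), C[Si](C)(Cl)C(C)(C)C
Why: Standard imidazole-promoted silylation of a secondary alcohol; only the O–H bond reacts, so the S configuration at the carbinol carbon is retained.

Step 7
Reactants: 10 (S)-2-(tert-butyldimethylsilyloxy)pent-4-ene
Product: 12 (S)-4-(tert-butyldimethylsilyloxy)pentan-1-ol, via B-alkyl-9-BBN adduct 11 (not isolated)
Conditions: 9-BBN (1.2 equiv), THF, 0 °C → rt; then aq. NaOH, 30 % H2O2, 0 °C → rt
Reagents that add atoms: hydrogen peroxide, OO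
Why: Brown hydroboration with 9-BBN places boron on the terminal carbon of the monosubstituted alkene, and alkaline peroxide oxidation replaces C–B by C–O without touching the remote stereocentre or the silyl ether.

Step 8
Reactants: 12 (S)-4-(tert-butyldimethylsilyloxy)pentan-1-ol
Product: 13 (S)-5-iodo-2-(tert-butyldimethylsilyloxy)pentane
Conditions: I2 (1.2 equiv), PPh3 (1.2 equiv), imidazole (1.5 equiv), CH2Cl2, 0 °C → rt
Reagents that add atoms: iodine, II
Why: The Garegg–Samuelsson variant of the Appel reaction converts the primary alcohol into the iodide by SN2 displacement under buffered conditions compatible with the secondary TBS ether.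

Step 9
Reactants: 13 (S)-5-iodo-2-(tert-butyldimethylsilyloxy)pentane; 14 acetylene
Product: 18 (1Z,6S)-1-iodo-6-(tert-butyldimethylsilyloxy)hept-1-ene, via alkyllithium 15 (not isolated), via dialkylcuprate 16 (not isolated), via Z-dialkenylcuprate 17 (not isolated)
Conditions: t-BuLi (2.1 equiv), Et2O–pentane, −78 °C; CuBr·SMe2 (0.5 equiv), −40 °C; HC≡CH (1.0 equiv per alkyl group), −50 → −25 °C; I2, THF, −78 → −20 °C
Reagents that add atoms: iodine, II
Why: Iodine–lithium exchange, Gilman cuprate formation and Normant syn-carbocupration of acetylene should give the Z-alkenylcuprate (C12'–C13' formed, C11'=C12' set Z by same-face delivery of carbon and copper), and iodinolysis of the C–Cu bond proceeds with retention, the hindered secondary silyl ether being inert to the organometallics below −25 °C.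

Step 10
Reactants: 18 (1Z,6S)-1-iodo-6-(tert-butyldimethylsilyloxy)hept-1-ene
Product: 20 (2Z,7S)-7-(tert-butyldimethylsilyloxy)oct-2-en-1-ol, via Z-alkenyllithium 19 (not isolated)
Conditions: t-BuLi (2.1 equiv), Et2O, −78 °C; dry (CH2O)n (excess), −78 °C → rt; H2O
Reagents that add atoms: paraformaldehyde (reacting as formaldehyde), C=O
Why: Iodine–lithium exchange on a Z-alkenyl iodide occurs with retention of geometry, and the configurationally stable alkenyllithium undergoes 1,2-addition to formaldehyde, installing C10' as a hydroxymethyl group.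

Step 11
Reactants: 20 (2Z,7S)-7-(tert-butyldimethylsilyloxy)oct-2-en-1-ol
Product: 21 (2S,6Z)-8-bromo-2-(tert-butyldimethylsilyloxy)oct-6-ene
Conditions: CBr4 (1.2 equiv), PPh3 (1.25 equiv), CH2Cl2, −20 → 0 °C; used at once
Reagents that add atoms: carbon tetrabromide, BrC(Br)(Br)Br
Why: Appel bromination of the primary allylic alcohol proceeds by direct SN2 displacement at C10' at low temperature, which should avoid allylic transposition and Z-to-E isomerisation and leaves the secondary TBS ether intact.

Step 12
Reactants: 8 1-(7-iodoheptyl)-3,5-bis(tert-butyldimethylsilyloxy)benzene; 14 acetylene; 21 (2S,6Z)-8-bromo-2-(tert-butyldimethylsilyloxy)oct-6-ene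
Product: 25 5-[(8Z,11Z,16S)-16-(tert-butyldimethylsilyloxy)heptadeca-8,11-dien-1-yl]-1,3-bis(tert-butyldimethylsilyloxy)benzene (hansfordiol D tris-TBS ether), via alkyllithium 22 (not isolated), via dialkylcuprate 23 (not isolated), via Z-dialkenylcuprate 24 (not isolated)
Conditions: 8 (1.3 equiv), t-BuLi (2.6 equiv), Et2O–pentane, −78 °C; CuBr·SMe2 (0.65 equiv), −40 °C; HC≡CH (1.3 equiv), −50 → −25 °C; then THF, P(OEt)3 (1 equiv), 21 (1.0 equiv), −40 → 0 °C
Reagents that add atoms: none
Why: t-BuLi performs iodine–lithium exchange on the primary iodide 8 (the second equivalent destroys t-BuI) and CuBr·SMe2 turns two alkyllithiums 22 into the Gilman cuprate 23, which π-complexes acetylene and delivers carbon and copper to the same face of the triple bond (syn-carbocupration), forming C7'–C8' and fixing C8'=C9' as Z in the alkenylcuprate 24, which keeps its geometry below −20 °C. Oxidative addition of 24 at the bromide-bearing CH2 of 21 and reductive elimination from the allyl(alkenyl)copper(III) species then form C9'–C10' with retention at the alkenyl carbon; the closest known reaction type is the allylation of acetylene-derived Z-alkenylcuprates with allylic halides. No ring is closed and no stereocentre is created; C16' is a remote silyl ether and is not involved. The step needs attack at the α-carbon (C10') and not the γ-carbon (C12') of the allylic bromide, with both Z geometries kept; the α-carbon is primary and unhindered whereas the γ-carbon carries the chain, a lithium homocuprate in THF-containing medium favours coupling at the less substituted terminus, and the low temperature should suppress π-allyl equilibration. Acetylene is symmetrical, so the addition has no regiochemistry to control, and one equivalent per alkyl group below −20 °C should prevent a second insertion. Silyl ethers tolerate organocopper reagents, and nothing in the flask is basic enough to remove the doubly allylic C10' hydrogens, so the skipped diene should not move into conjugation.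

Step 13
Reactants: 25 hansfordiol D tris-TBS ether
Product: 26 hansfordiol D, 5-[(8Z,11Z,16S)-16-hydroxyheptadeca-8,11-dien-1-yl]benzene-1,3-diol
Conditions: TBAF (5 equiv), THF, 0 °C → rt, argon; then 0.5 M HCl to pH 6
Reagents that add atoms: none
Why: Fluoride-induced Si–O cleavage (TBAF desilylation) removes the two aryl silyl ethers rapidly and the secondary alkyl silyl ether more slowly, without affecting the skipped Z,Z-diene or the C16' configuration, and mild acidification returns the neutral resorcinol.

**Compound list**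

1 | methyl 3,5-dihydroxybenzoate | COC(=O)c1cc(O)cc(O)c1 | starting material
2 | methyl 3,5-bis(tert-butyldimethylsilyloxy)benzoate | COC(=O)c1cc(O[Si](C)(C)C(C)(C)C)cc(O[Si](C)(C)C(C)(C)C)c1 | intermediate
3 | [3,5-bis(tert-butyldimethylsilyloxy)phenyl]methanol | OCc1cc(O[Si](C)(C)C(C)(C)C)cc(O[Si](C)(C)C(C)(C)C)c1 | intermediate
4 | 3,5-bis(tert-butyldimethylsilyloxy)benzyl bromide | BrCc1cc(O[Si](C)(C)C(C)(C)C)cc(O[Si](C)(C)C(C)(C)C)c1 | intermediate
5 | 1-bromo-6-chlorohexane | ClCCCCCCBr | starting material
6 | 6-chlorohexylmagnesium bromide | ClCCCCCC[Mg]Br | intermediate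
7 | 1-(7-chloroheptyl)-3,5-bis(tert-butyldimethylsilyloxy)benzene | ClCCCCCCCc1cc(O[Si](C)(C)C(C)(C)C)cc(O[Si](C)(C)C(C)(C)C)c1 | intermediate
8 | 1-(7-iodoheptyl)-3,5-bis(tert-butyldimethylsilyloxy)benzene | ICCCCCCCc1cc(O[Si](C)(C)C(C)(C)C)cc(O[Si](C)(C)C(C)(C)C)c1 | intermediate
9 | (S)-pent-4-en-2-ol | C[C@H](O)CC=C | starting material
10 | (S)-2-(tert-butyldimethylsilyloxy)pent-4-ene | C[C@H](O[Si](C)(C)C(C)(C)C)CC=C | intermediate
11 | 9-[(S)-4-(tert-butyldimethylsilyloxy)pentyl]-9-borabicyclo[3.3.1]nonane | C[C@H](O[Si](C)(C)C(C)(C)C)CCCB1C2CCCC1CCC2 | intermediate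
12 | (S)-4-(tert-butyldimethylsilyloxy)pentan-1-ol | C[C@H](O[Si](C)(C)C(C)(C)C)CCCO | intermediate
13 | (S)-5-iodo-2-(tert-butyldimethylsilyloxy)pentane | C[C@H](O[Si](C)(C)C(C)(C)C)CCCI | intermediate
14 | acetylene | C#C | starting material
15 | (S)-4-(tert-butyldimethylsilyloxy)pentyllithium | C[C@H](O[Si](C)(C)C(C)(C)C)CCC[Li] | intermediate
16 | lithium bis[(S)-4-(tert-butyldimethylsilyloxy)pentyl]cuprate | [Li+].C[C@H](O[Si](C)(C)C(C)(C)C)CCC[Cu-]CCC[C@H](C)O[Si](C)(C)C(C)(C)C | intermediate
17 | lithium bis[(1Z,6S)-6-(tert-butyldimethylsilyloxy)hept-1-enyl]cuprate | [Li+].C[C@H](O[Si](C)(C)C(C)(C)C)CCC/C=C\[Cu-]/C=C\CCC[C@H](C)O[Si](C)(C)C(C)(C)C | intermediate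
18 | (1Z,6S)-1-iodo-6-(tert-butyldimethylsilyloxy)hept-1-ene | C[C@H](O[Si](C)(C)C(C)(C)C)CCC/C=C\I | intermediate
19 | (1Z,6S)-6-(tert-butyldimethylsilyloxy)hept-1-enyllithium | C[C@H](O[Si](C)(C)C(C)(C)C)CCC/C=C\[Li] | intermediate
20 | (2Z,7S)-7-(tert-butyldimethylsilyloxy)oct-2-en-1-ol | C[C@H](O[Si](C)(C)C(C)(C)C)CCC/C=C\CO | intermediate
21 | (2S,6Z)-8-bromo-2-(tert-butyldimethylsilyloxy)oct-6-ene | C[C@H](O[Si](C)(C)C(C)(C)C)CCC/C=C\CBr | intermediate
22 | 7-[3,5-bis(tert-butyldimethylsilyloxy)phenyl]heptyllithium | [Li]CCCCCCCc1cc(O[Si](C)(C)C(C)(C)C)cc(O[Si](C)(C)C(C)(C)C)c1 | intermediate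
23 | lithium bis{7-[3,5-bis(tert-butyldimethylsilyloxy)phenyl]heptyl}cuprate | [Li+].CC(C)(C)[Si](C)(C)Oc1cc(CCCCCCC[Cu-]CCCCCCCc2cc(O[Si](C)(C)C(C)(C)C)cc(O[Si](C)(C)C(C)(C)C)c2)cc(O[Si](C)(C)C(C)(C)C)c1 | intermediate
24 | lithium bis{(1Z)-9-[3,5-bis(tert-butyldimethylsilyloxy)phenyl]non-1-enyl}cuprate | [Li+].CC(C)(C)[Si](C)(C)Oc1cc(CCCCCCC/C=C\[Cu-]/C=C\CCCCCCCc2cc(O[Si](C)(C)C(C)(C)C)cc(O[Si](C)(C)C(C)(C)C)c2)cc(O[Si](C)(C)C(C)(C)C)c1 | intermediate
25 | 5-[(8Z,11Z,16S)-16-(tert-butyldimethylsilyloxy)heptadeca-8,11-dien-1-yl]-1,3-bis(tert-butyldimethylsilyloxy)benzene | C[C@H](O[Si](C)(C)C(C)(C)C)CCC/C=C\C/C=C\CCCCCCCc1cc(O[Si](C)(C)C(C)(C)C)cc(O[Si](C)(C)C(C)(C)C)c1 | intermediate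
26 | hansfordiol D, 5-[(8Z,11Z,16S)-16-hydroxyheptadeca-8,11-dien-1-yl]benzene-1,3-diol | C[C@H](O)CCC/C=C\C/C=C\CCCCCCCc1cc(O)cc(O)c1 | target

**Count**

Total steps: 13. Longest linear sequence: 8 steps (steps 6–13, from (S)-pent-4-en-2-ol); the aryl branch (steps 1–5) joins at step 12.

**Steps most likely to fail**

1. Step 12. The alkenylcopper may attack the γ-carbon (C12') of the allylic bromide, giving a branched diene. The allylcopper(III) intermediate may also equilibrate through a π-allyl species so that the C11'=C12' Z geometry erodes. A lesser concern is attack of the alkyllithium on an aryl silyl ether before transmetalation. The fallback gives up the allylation and makes C11'=C12' by a Z-selective Wittig reaction, keeping the acetylene carbocupration for C7'–C9'. It sets out from 8 and 14: cuprate 24 is generated as in step 12 and treated with ethylene oxide (−40 → 0 °C), which should give (3Z)-11-[3,5-bis(tert-butyldimethylsilyloxy)phenyl]undec-3-en-1-ol F1. Iodination (I2, PPh3, imidazole) should convert it into 1-[(8Z)-11-iodoundec-8-en-1-yl]-3,5-bis(tert-butyldimethylsilyloxy)benzene F2. Heating with PPh3 in MeCN should give {(3Z)-11-[3,5-bis(tert-butyldimethylsilyloxy)phenyl]undec-3-en-1-yl}triphenylphosphonium iodide F3. Deprotonation with NaHMDS (THF, −78 °C) gives {(3Z)-11-[3,5-bis(tert-butyldimethylsilyloxy)phenyl]undec-3-en-1-ylidene}triphenylphosphorane F4. This ylide is combined with (S)-5-(tert-butyldimethylsilyloxy)hexanal F5, obtained from allylic alcohol 20 by ozonolysis (O3, CH2Cl2, −78 °C; PPh3). The salt-free Wittig reaction of this non-stabilised ylide should give the Z alkene and thus 25, where the route is rejoined before step 13.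

2. Step 9. The silyloxyalkyllithium may be protonated or only partly formed, or a second molecule of acetylene may insert into the alkenylcuprate, giving dienyl iodides that are hard to remove. The fallback sets out from iodide 13 and replaces carbocupration by acetylide alkylation and semi-hydrogenation. The dianion of propargyl alcohol (LiNH2, liquid NH3–THF) is alkylated with 13 to give (S)-7-(tert-butyldimethylsilyloxy)oct-2-yn-1-ol F6. Lindlar hydrogenation (Pd/CaCO3/Pb, quinoline, H2, EtOAc) should then give the Z-allylic alcohol 20, rejoining the route before step 11 and bypassing step 10.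

3. Step 10. The alkenyllithium may be protonated by moisture held in paraformaldehyde, or depolymerisation may be too slow, so that the des-iodo terminal alkene forms instead of the allylic alcohol. The fallback sets out from vinyl iodide 18 and avoids the organolithium. Palladium-catalysed methoxycarbonylation (PdCl2(PPh3)2 cat., CO 1 atm, MeOH, Et3N, DMF, 50 °C) with retention of alkene geometry should give methyl (2Z,7S)-7-(tert-butyldimethylsilyloxy)oct-2-enoate F7. DIBAL-H reduction (CH2Cl2, −78 °C) should then give 20, rejoining the route before step 11.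

**Further compounds**

F1 | step 12 | (3Z)-11-[3,5-bis(tert-butyldimethylsilyloxy)phenyl]undec-3-en-1-ol | OCC/C=C\CCCCCCCc1cc(O[Si](C)(C)C(C)(C)C)cc(O[Si](C)(C)C(C)(C)C)c1
F2 | step 12 | 1-[(8Z)-11-iodoundec-8-en-1-yl]-3,5-bis(tert-butyldimethylsilyloxy)benzene | ICC/C=C\CCCCCCCc1cc(O[Si](C)(C)C(C)(C)C)cc(O[Si](C)(C)C(C)(C)C)c1
F3 | step 12 | {(3Z)-11-[3,5-bis(tert-butyldimethylsilyloxy)phenyl]undec-3-en-1-yl}triphenylphosphonium iodide | [I-].c1ccc(cc1)[P+](CC/C=C\CCCCCCCc1cc(O[Si](C)(C)C(C)(C)C)cc(O[Si](C)(C)C(C)(C)C)c1)(c1ccccc1)c1ccccc1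
F4 | step 12 | {(3Z)-11-[3,5-bis(tert-butyldimethylsilyloxy)phenyl]undec-3-en-1-ylidene}triphenylphosphorane | c1ccc(cc1)P(=CC/C=C\CCCCCCCc1cc(O[Si](C)(C)C(C)(C)C)cc(O[Si](C)(C)C(C)(C)C)c1)(c1ccccc1)c1ccccc1
F5 | step 12 | (S)-5-(tert-butyldimethylsilyloxy)hexanal | C[C@H](O[Si](C)(C)C(C)(C)C)CCCC=O
F6 | step 9 | (S)-7-(tert-butyldimethylsilyloxy)oct-2-yn-1-ol | C[C@H](O[Si](C)(C)C(C)(C)C)CCCC#CCO
F7 | step 10 | methyl (2Z,7S)-7-(tert-butyldimethylsilyloxy)oct-2-enoate | C[C@H](O[Si](C)(C)C(C)(C)C)CCC/C=C\C(=O)OC
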